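Remark: the SMILES is read as cyclohex-2-en-1-one carrying an unbranched nonadecyl chain (19 carbons) on C3. There is no stereocentre, so no configuration has to be set. Ring atoms are C1–C6 (C1 is the carbonyl carbon) and chain atoms are C1'–C19'.

## Structural features

Compound 7 has one ring, a cyclohex-2-en-1-one (C1=O, C2=C3, methylenes C4–C6), and one substituent, a saturated unbranched C19 chain on the β-carbon C3. It has no stereocentre and no stereogenic double bond, so the problem is one of connectivity and regiochemistry: the chain must end up on C3 and not on C2, C4 or C6. The only reactive group is the enone. It tolerates acid, but under base it can enolise at C6, C4 or C1' (deconjugation, self-condensation), and it accepts nucleophiles at C1 and C3. The chain has an odd carbon count, whereas commodity long-chain reagents are even (C18, C20), so a plan that takes 18 chain carbons from a C18 reagent is better supplied than one that needs a C19 reagent. The feature the key step exploits is the oxidation pattern of the four contiguous atoms C1(=O)–C2H=C3–C1'H2. C1/C2 and C3/C1' are each an alkyne plus or minus water, and the three methylenes C4–C6 hold them in a 1,6 relationship. Compound 7 (C25H46O) is therefore an isomer of an acyclic 1,6-diyne (C25H44) plus one molecule of water. The real difficulty is to close the six-membered ring and fix the chain at C3 in one regiodefined operation, while handling waxy, non-polar intermediates that are hard to separate from each other.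

## Logic of the disconnections

**Disconnection 1 (7 to 4).** The C2=C3 double bond is first moved to the exocyclic C3=C1' position, which gives 6. The ring bond C2–C3 is then cut, which gives 5, with C2 as an enol carbon and C3/C1' as an internal alkyne. Finally the C1=O bond is cut and the oxygen is returned to water, so that C1/C2 become a terminal alkyne, which gives 4. The cut is made there because these four atoms sit at alkyne oxidation level and the three methylenes between them are exactly the tether needed for a six-membered closure. The gain is large: the ring and the only functional group disappear, and 4 is an acyclic hydrocarbon with two alkynes and no regiochemical question beyond their spacing. The forward step must hydrate only the terminal alkyne, in the Markovnikov sense, and must close C2–C3 through the methyl-side enol (6-exo-dig) before a second hydration occurs. In one sentence: the ring of 7 is closed between C2 and C3 by a gold-catalysed hydrative carbocyclisation of the acyclic diyne 4.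

**Disconnection 2 (4 to 1 and 2, through 3).** The bond cut is C7–C8 of 4, which is C1'–C2' of the chain in 7. It is an sp–sp3 bond next to the internal alkyne, so it maps onto an acetylide alkylation. The cut splits the odd C19 chain into one carbon that belongs to the diyne and an even C18 electrophile, and it leaves two purchasable compounds: the symmetrical C7 diyne 1 and the commodity bromide 2. The forward step must functionalise only one end of the symmetrical 1, which calls for statistical control (excess of 1, one equivalent of base) through the monoanion 3.

## Other disconnections considered

**Alternative 1:** Cut of the exocyclic bond C3–C1'. The forward key step is a Stork–Danheiser sequence. The Grignard reagent A2 (nonadecylmagnesium bromide) adds 1,2 to the vinylogous ester A1 (3-ethoxycyclohex-2-en-1-one) to give the tertiary allylic alcohol A3 (3-ethoxy-1-nonadecylcyclohex-2-en-1-ol). Aqueous acid then hydrolyses A3 with allylic transposition to 7. This is the route that comes to mind first, and it is short and dependable. It is not chosen for three reasons. It leaves the ring untouched and so fails the first test. It brings in the whole chain as an odd-carbon C19 organometallic for which there is no commodity source, whereas the chosen plan takes 18 of the 19 carbons from 2. At equal step count it also spends a stoichiometric organomagnesium reagent and an ethoxy leaving group, where the chosen key step only adds water.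

**Alternative 2:** Cut of the chain bond C2'–C3'. The forward key step is a mixed Kolbe electrolysis at a platinum anode: anodic decarboxylation and radical–radical heterocoupling of the enone acid A4 (3-(3-oxocyclohex-1-en-1-yl)propanoic acid) with an excess of A5 (octadecanoic acid), a union of two carbons of like polarity that would give 7 directly. The chosen plan is preferred on three grounds:
- Mechanism: two primary radicals of similar reactivity couple statistically, so the cross product is accompanied by both symmetrical dimers, all of them waxy and non-polar.
- Structure: the radical from A4 is homoallylic to the enone double bond and can close reversibly to a cyclopropylcarbinyl radical stabilised by the carbonyl group, which opens paths to coupling at C2. The enone is also a radical acceptor.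
- Step economy: A4 is not a stock compound and needs about two steps of its own, so the route is at least three steps with a difficult separation.

**Alternative 3:** Cut of C1–C2 and C1–C6, with the carbonyl carbon coming from carbon monoxide. The forward key step is a carbonylative [5+1] ring expansion of the vinylcyclopropane A7 (2-cyclopropylhenicos-1-ene) with CO, catalysed by [Rh(CO)2Cl]2 (monovalent rhodium). It would give the β,γ-enone A8 (3-nonadecylcyclohex-3-en-1-one), which base would conjugate to 7. A7 would come from the ketone A6 (1-cyclopropylicosan-1-one) by Wittig methylenation, and A6 from 2 by enolate alkylation. The regiochemistry is sound, because cleavage of the cyclopropane bond next to the alkene places the substituted alkene carbon β to the new carbonyl. The chosen plan is preferred on step economy (four steps against two), because it avoids pressurised CO and a separate double-bond isomerisation, and because A6 uses the same C1 + C18 split of the chain and so offers no supply advantage.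

Key step: step 2

## Route

Step 1
Reactants: 1 hepta-1,6-diyne; 2 1-bromooctadecane
Product: 4 pentacosa-1,6-diyne, via lithium hepta-1,6-diyn-1-ide 3 (not isolated)
Conditions: 1 (3 equiv), n-BuLi (1.0 equiv), THF, −78 °C; then 2 (0.9 equiv), DMPU, 0 → 40 °C
Reagents that add atoms: none
Why: One equivalent of n-BuLi on a threefold excess of the symmetrical diyne 1 should give mainly the monolithium acetylide 3, which displaces bromide from the primary bromide 2 in an SN2 acetylide alkylation accelerated by DMPU; the excess of 1 suppresses double alkylation and is recovered by distillation, and no stereocentre is formed.

Step 2
Reactants: 4 pentacosa-1,6-diyne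
Product: 7 3-nonadecylcyclohex-2-en-1-one, via pentacos-6-yn-2-one 5 (not isolated), via (Z)-3-nonadecylidenecyclohexan-1-one 6 (not isolated)
Conditions: MeAu(PPh3) (2 mol %), MsOH (0.5 equiv), H2O (2 equiv), MeOH/1,4-dioxane (1:1), 70 °C
Reagents that add atoms: water (O)
Why: MeAu(PPh3) and MsOH give a cationic phosphine complex of monovalent gold that π-activates both alkynes, and water should add in the Markovnikov sense to the unhindered terminal alkyne first to give methyl ketone 5. The methyl-side enol of 5 then attacks the gold-bound internal alkyne at its proximal carbon anti to the metal, and protodeauration of the vinylgold species gives the β,γ-unsaturated ketone 6; acid finally moves the exocyclic double bond into the ring and into conjugation to give 7. The closest known reaction type is the gold-catalysed hydrative cyclisation of 1,6-diynes to 3-substituted cyclohex-2-en-1-ones, itself a hydration followed by a Conia-ene-type enol–alkyne addition. The one ring is closed in the 6-exo-dig mode, which forms the C2–C3 bond of 7; the 7-endo-dig closure from the same enol and the 4-exo-dig or 5-endo-dig closures from the ring-side enol are less favourable. No stereocentre is formed, and the Z geometry that anti addition gives to the exocyclic alkene of 6 is erased by the isomerisation. The step needs chemoselectivity between the two alkynes and regioselectivity in the C–C bond formation: the first rests on the faster gold-catalysed hydration of terminal alkynes, the second on the fact that only the methyl carbon of 5 can reach the alkyne through a six-membered transition state. Water is held near two equivalents so that carbocyclisation outruns a second hydration, which would lead through an open-chain diketone to an aldol closure of uncertain direction. The product is the thermodynamic sink, since the endocyclic trisubstituted enone is the most stable double-bond isomer.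

## Compound list

1 | hepta-1,6-diyne | C#CCCCC#C | starting material
2 | 1-bromooctadecane | CCCCCCCCCCCCCCCCCCBr | starting material
3 | lithium hepta-1,6-diyn-1-ide | [Li]C#CCCCC#C | intermediate
4 | pentacosa-1,6-diyne | C#CCCCC#CCCCCCCCCCCCCCCCCCC | intermediate
5 | pentacos-6-yn-2-one | CC(=O)CCCC#CCCCCCCCCCCCCCCCCCC | intermediate
6 | (Z)-3-nonadecylidenecyclohexan-1-one | O=C1C/C(=C\CCCCCCCCCCCCCCCCCC)CCC1 | intermediate
7 | 3-nonadecylcyclohex-2-en-1-one | CCCCCCCCCCCCCCCCCCCC1=CC(=O)CCC1 | target

## Step count and risk

Total step count: 2. Longest linear sequence: 2 steps. The route has only two steps, so both are assessed; there are no further steps to rank.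

**Step 2 (key step).** Three processes are the most likely to go wrong.
- Loss of regiocontrol by over-hydration. If a second water adds to the internal alkyne before the C2–C3 bond forms (a process the new carbonyl oxygen can assist), the substrate becomes an open-chain diketone. Its acid-catalysed aldol closure can run through the chain-side enol and place the chain on C2 with a methyl group on C3.
- Hydration in the wrong order. Hydration of the internal alkyne before the terminal one diverts material to five-membered or regioisomeric six-membered products.
- Slow ring closure. The 6-exo-dig closure on a non-terminal alkyne has no gem-disubstituent effect in the tether to help it, which gives the competing processes more time.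

Fallback (known chemistry, arene dearomatisation in place of diyne cyclisation; it sets out from 2 and returns at 7). Compound 2 is coupled with purchased (3-methoxybenzyl)magnesium chloride under Li2CuCl4 catalysis (THF, 0 °C → rt; copper-catalysed Kochi-type alkyl–alkyl coupling) to give 1-methoxy-3-nonadecylbenzene F1. Birch reduction (Li, liquid NH3/THF, t-BuOH, −78 → −33 °C) should give 1-methoxy-5-nonadecylcyclohexa-1,4-diene F2; the regiochemistry is fixed because both donor substituents remain on sp2 carbons. Aqueous HCl in THF then hydrolyses the enol ether and moves the remaining double bond into conjugation, which gives 7 with the chain necessarily on C3.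

**Step 1.** Two processes are the most likely to go wrong.
- Over-alkylation. Proton exchange between the product alkyne and unreacted acetylide 3 would lead to alkylation at both ends of the diyne.
- Sluggish substitution. A slow SN2 reaction of the poorly soluble long-chain bromide would allow competing elimination.

Either process leaves hydrocarbon mixtures that are hard to separate from 4.

Fallback (linear construction of the unsymmetrical diyne with one terminus masked, in place of desymmetrising 1; it sets out from 2 and returns at 4). Compound 2 is treated with the lithium acetylide–ethylenediamine complex LiC≡CH·H2NCH2CH2NH2 in DMSO to give icos-1-yne F3. Deprotonation with n-BuLi in THF and alkylation with purchased (5-iodopent-1-yn-1-yl)trimethylsilane in THF/DMPU should give trimethyl(pentacosa-1,6-diyn-1-yl)silane F4. K2CO3 in MeOH removes the silyl group and gives 4. Each alkylation is then a 1:1 reaction with no statistical component.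

## Further compounds

F1 | step 2 | 1-methoxy-3-nonadecylbenzene | COc1cccc(CCCCCCCCCCCCCCCCCCC)c1
F2 | step 2 | 1-methoxy-5-nonadecylcyclohexa-1,4-diene | COC1=CCC=C(CCCCCCCCCCCCCCCCCCC)C1
F3 | step 1 | icos-1-yne | C#CCCCCCCCCCCCCCCCCCC
F4 | step 1 | trimethyl(pentacosa-1,6-diyn-1-yl)silane | C[Si](C)(C)C#CCCCC#CCCCCCCCCCCCCCCCCCC
A1 | alternative 1 | 3-ethoxycyclohex-2-en-1-one | CCOC1=CC(=O)CCC1
A2 | alternative 1 | nonadecylmagnesium bromide | CCCCCCCCCCCCCCCCCCC[Mg]Br
A3 | alternative 1 | 3-ethoxy-1-nonadecylcyclohex-2-en-1-ol | CCOC1=CC(O)(CCCCCCCCCCCCCCCCCCC)CCC1
A4 | alternative 2 | 3-(3-oxocyclohex-1-en-1-yl)propanoic acid | O=C1C=C(CCC(=O)O)CCC1
A5 | alternative 2 | octadecanoic acid | CCCCCCCCCCCCCCCCCC(=O)O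
A6 | alternative 3 | 1-cyclopropylicosan-1-one | O=C(CCCCCCCCCCCCCCCCCCC)C1CC1
A7 | alternative 3 | 2-cyclopropylhenicos-1-ene | C=C(CCCCCCCCCCCCCCCCCCC)C1CC1
A8 | alternative 3 | 3-nonadecylcyclohex-3-en-1-one | O=C1CC(CCCCCCCCCCCCCCCCCCC)=CCC1
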